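**Plan**

1. Locants follow the germacranolide skeleton (ring C1–C10; lactone C12(=O)–C11(=C13H2); ester carbon C14 on C10; CH2OH = C15 on C4). After desilylation, the lactone oxygen is taken out of C12–O–C6, which leaves a 2-methylenecyclobutanone with C12 bonded to C6, a temporary C–C bond that a Baeyer–Villiger oxidation later opens.
2. That four-membered ring is cut at C11–C12 and C6–C7: an intramolecular [2+2] cycloaddition of the vinylketene C12=C6 (vinyl group C5=C4) with the internal π bond C7=C11 of the terminal allene C7=C11=C13. It closes the cyclobutanone and the ten-membered ring together from open-chain acid 29.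
3. The feature that allows this is the contiguous array C12–C11–C7–C6 with exocyclic C13 and an allylic C6: it is the retron of a ketene–allene adduct, and C6 (secondary, allylic) is the carbon that migrates to oxygen.
4. Acid 29 is cut at C1–C2 (acetylide alkylation), C10–C14 (hydrostannation, iodination, carbonylation of alkyne C10≡C1), C11–C13 (Crabbé homologation of alkyne C7≡C11) and C4=C5 (Horner–Wadsworth–Emmons).
5. Forward: iodide 9 (steps 1–6) and diyne 13 from L-threitol acetonide (steps 7–8) are joined (step 9). Enoate, allene and the two esters follow (steps 10–17), then the acid (18–19), the double ring closure (20), oxygen insertion to the lactone (21) and desilylation (22).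
6. Stereochemistry: C8 and C9 come from the chiral pool; the olefin geometries come from the olefination (C4=C5) and the syn-hydrostannation (C1=C10); C7 and C6 are set in the cycloaddition under control of C8 and the ring fusion, and C6 is retained in the oxygen insertion.

Key step: step 20

Assumption: aldehyde 4 is taken as purchasable (otherwise two routine steps from propane-1,3-diol).

**Route**

Step 1
Reactants: 1 triethyl phosphonoacetate; 2 tert-butyl(2-iodoethoxy)dimethylsilane
Product: 3 ethyl 4-[(tert-butyldimethylsilyl)oxy]-2-(diethoxyphosphoryl)butanoate (racemic)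
Conditions: NaH, DMF, 0 °C; then 2, 0 → 50 °C
Reagents that add atoms: none
Why: SN2 C-alkylation of the sodium phosphonoacetate carbanion by a primary iodide is the standard entry to α-substituted Horner–Wadsworth–Emmons reagents and places C3–C2 on the future C4.

Step 2
Reactants: 3 alkylated phosphonate; 4 3-[(4-methoxyphenyl)methoxy]propanal
Product: 5 ethyl (2E)-2-{2-[(tert-butyldimethylsilyl)oxy]ethyl}-5-[(4-methoxyphenyl)methoxy]pent-2-enoate
Conditions: NaH, THF, 0 °C; then 4, −20 °C → rt
Reagents that add atoms: none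
Why: Horner–Wadsworth–Emmons olefination of the α-branched phosphonate should give mainly the (E)-enoate, in which C6 is trans to the ester carbon C15 and cis to C3 as the C4=C5 bond of the target requires; the minor (Z)-isomer is removed by chromatography.

Step 3
Reactants: 5 (E)-enoate
Product: 6 (2E)-2-{2-[(tert-butyldimethylsilyl)oxy]ethyl}-5-[(4-methoxyphenyl)methoxy]pent-2-en-1-ol
Conditions: i-Bu2AlH, CH2Cl2, −78 °C
Reagents that add atoms: none
Why: 1,2-reduction of the conjugated ester by diisobutylaluminium hydride gives the allylic alcohol (C15) and leaves the silyl and benzyl ethers untouched.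

Step 4
Reactants: 6 allylic alcohol
Product: 7 bis-silyl ether (15-O-TBDPS; 2-O-TBS)
Conditions: TBDPSCl, imidazole, DMF, rt
Reagents that add atoms: tert-butyl(chloro)diphenylsilane, CC(C)(C)[Si](Cl)(c1ccccc1)c1ccccc1
Why: Imidazole-promoted O-silylation protects the C15 hydroxyl with a group that survives every later step up to the last.

Step 5
Reactants: 7 bis-silyl ether
Product: 8 (3E)-3-{[(tert-butyldiphenylsilyl)oxy]methyl}-6-[(4-methoxyphenyl)methoxy]hex-3-en-1-ol
Conditions: PPTS, MeOH, rt
Reagents that add atoms: none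
Why: Acid-catalysed methanolysis cleaves the primary tert-butyldimethylsilyl ether much faster than the tert-butyldiphenylsilyl ether, so only the C2 hydroxyl is freed.

Step 6
Reactants: 8 primary alcohol
Product: 9 homoallylic iodide (C2–I)
Conditions: I2, PPh3, imidazole, CH2Cl2, 0 °C
Reagents that add atoms: iodine, II
Why: Appel-type iodination converts the unhindered primary alcohol into the iodide by SN2 displacement of the oxyphosphonium group.

Step 7
Reactants: 10 (4S,5S)-2,2-dimethyl-1,3-dioxolane-4,5-dimethanol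
Product: 12 (4S,5S)-4,5-diethynyl-2,2-dimethyl-1,3-dioxolane, via dialdehyde 11 (not isolated)
Conditions: (COCl)2, DMSO, CH2Cl2, −78 °C; Et3N; then crude 11, dimethyl (1-diazo-2-oxopropyl)phosphonate, K2CO3, MeOH, 0 °C → rt
Reagents that add atoms: dimethyl (1-diazo-2-oxopropyl)phosphonate, CC(=O)C(=[N+]=[N-])P(=O)(OC)OC
Why: Swern oxidation gives the fragile dialdehyde, which is homologated at once by the Ohira–Bestmann variant of the Seyferth–Gilbert reaction; both stereocentres come unchanged from the tartrate-derived diol because the trans-acetonide is also the thermodynamic isomer.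

Step 8
Reactants: 12 C2-symmetric diyne
Product: 13 (4S,5S)-4-ethynyl-2,2-dimethyl-5-{[tri(propan-2-yl)silyl]ethynyl}-1,3-dioxolane
Conditions: n-BuLi (1.0 equiv), THF, −78 °C; then i-Pr3SiOTf, −78 °C → rt
Reagents that add atoms: tri(propan-2-yl)silyl trifluoromethanesulfonate, CC(C)[Si](OS(=O)(=O)C(F)(F)F)(C(C)C)C(C)C
Why: Monolithiation and C-silylation of the diyne is statistical but gives one monosilyl product because the two alkynes are homotopic; unreacted 12 and the bis-silyl compound are recycled, and the bulky silyl group later keeps this alkyne out of the hydrostannation.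

Step 9
Reactants: 13 monosilylated diyne; 9 homoallylic iodide
Product: 14 coupled internal alkyne (C10≡C1 bonded to C2)
Conditions: 13, n-BuLi, THF, −78 °C; then 9, DMPU, −78 °C → rt
Reagents that add atoms: none
Why: SN2 alkylation of the lithium acetylide by the primary iodide in a dipolar cosolvent forms the C1–C2 bond and unites the two fragments.

Step 10
Reactants: 14 internal alkyne
Product: 16 (E)-alkenyl iodide acetonide (iodine on C10; C2 trans to iodine), via alkenylstannane 15 (not isolated)
Conditions: Bu3SnH, PdCl2(PPh3)2 (cat.), THF, 0 °C → rt; then I2, CH2Cl2, 0 °C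
Reagents that add atoms: iodine, II
Why: Palladium-catalysed syn-hydrostannation places tin on the alkyne carbon next to the oxygenated C9 and hydrogen on C1, and iododestannylation proceeds with retention, so C2 ends trans to iodine (later to the ester), which is the C1=C10 geometry of the target.

Step 11
Reactants: 16 alkenyl iodide acetonide
Product: 17 alkenyl iodide 8,9-diol
Conditions: AcOH/H2O (4:1), 40 °C
Reagents that add atoms: none
Why: Acid-catalysed acetal hydrolysis is done here, before any ester is present, so that the freed 8-hydroxyl cannot lactonise onto C14; the aryl ether, silyl ether and silylalkyne tolerate dilute acetic acid.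

Step 12
Reactants: 17 diol
Product: 18 8-O-triethylsilyl ether (9-OH free)
Conditions: Et3SiOTf (1.0 equiv), 2,6-lutidine, CH2Cl2, −78 °C
Reagents that add atoms: triethylsilyl trifluoromethanesulfonate, CC[Si](CC)(CC)OS(=O)(=O)C(F)(F)F
Why: Sterically controlled monosilylation should take O8, next to the slim alkyne, in preference to O9, which is shielded by the adjacent iodoalkene; this is where the two oxygens are told apart.

Step 13
Reactants: 18 alkenyl iodide
Product: 19 methyl (E)-enoate (C14 installed; 9-OH free)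
Conditions: Pd(PPh3)4 (cat.), CO (1 atm), MeOH, Et3N, DMF, 50 °C
Reagents that add atoms: carbon monoxide, [C-]#[O+]; methanol, CO
Why: Palladium-catalysed methoxycarbonylation of the alkenyl iodide (oxidative addition to zerovalent palladium, CO insertion, methanolysis) installs C14 with retention of olefin geometry, methanol as cosolvent outcompeting the neighbouring hydroxyl for the acylpalladium.

Step 14
Reactants: 19 silylalkyne
Product: 21 terminal alkyne (C7≡C11–H), via silver acetylide 20 (not isolated)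
Conditions: AgF, MeCN, rt, dark; then 1 M HCl
Reagents that add atoms: none
Why: Silver fluoride cleaves the alkynyl C–Si bond by way of the silver acetylide, which acid protonates; this desilylation should spare the silyl ethers and the ester.

Step 15
Reactants: 21 terminal alkyne
Product: 23 terminal allene (C7=C11=C13), via Mannich base 22 (not isolated)
Conditions: CuI, (c-C6H11)2NH, (CH2O)n, 1,4-dioxane, reflux
Reagents that add atoms: formaldehyde (as paraformaldehyde), C=O
Why: Crabbé homologation: a copper-mediated Mannich reaction with formaldehyde and the secondary amine, then 1,5-hydride transfer from the amine and loss of the imine, turns C7≡C11 into the terminal allene without affecting the remote enoate.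

Step 16
Reactants: 23 allenyl alcohol (9-OH)
Product: 24 9-O-acetate (8-O-triethylsilyl)
Conditions: Ac2O, DMAP, pyridine, CH2Cl2, 0 °C
Reagents that add atoms: acetic anhydride, CC(=O)OC(C)=O
Why: DMAP-catalysed acetylation of the only free hydroxyl is placed after the amine-mediated step because the resulting allylic acetate of the Morita–Baylis–Hillman type is sensitive to amines.

Step 17
Reactants: 24 silyl ether acetate
Product: 26 8-O-isobutyrate 9-O-acetate, via 8-alcohol 25 (not isolated)
Conditions: PPTS, MeOH, 0 °C; then i-PrCOCl, pyridine, DMAP (cat.), CH2Cl2, −20 → 0 °C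
Reagents that add atoms: 2-methylpropanoyl chloride, CC(C)C(Cl)=O
Why: Mild acid-catalysed methanolysis removes the secondary triethylsilyl ether in the presence of the diphenylsilyl ether, and the crude alcohol is acylated at once (nucleophilic acyl substitution), which keeps short the time in which the free 8-hydroxyl could lactonise onto C14 or accept the acetyl group from O9.

Step 18
Reactants: 26 p-methoxybenzyl ether
Product: 27 primary alcohol (C12–OH)
Conditions: DDQ, CH2Cl2/pH 7 buffer, 0 °C
Reagents that add atoms: none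
Why: Oxidative cleavage of the p-methoxybenzyl ether by DDQ (hydride abstraction, hydrolysis of the oxocarbenium ion) is selective for the electron-rich benzyl ether over the allene, olefins and esters.

Step 19
Reactants: 27 homoallylic alcohol
Product: 29 β,γ-unsaturated acid (C12 acid), via aldehyde 28 (not isolated)
Conditions: Dess–Martin periodinane, NaHCO3, CH2Cl2, 0 °C; then NaClO2, NaH2PO4, 2-methylbut-2-ene, t-BuOH/H2O, 0 °C
Reagents that add atoms: sodium chlorite, [Na+].[O-]Cl=O
Why: Dess–Martin oxidation followed without delay by Pinnick oxidation gives the acid under buffered conditions that should avoid migration of the C4=C5 double bond into conjugation.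

Step 20
Reactants: 29 β,γ-unsaturated acid
Product: 32 trans-fused 2-methylenecyclobutanone (ten-membered ring closed; 6R,7R,8S,9S), via acid chloride 30 (not isolated), via vinylketene 31 (not isolated)
Conditions: 1-chloro-N,N,2-trimethylprop-1-en-1-amine, CH2Cl2, 0 °C → rt; then syringe-pump addition over 12 h to i-Pr2NEt in toluene (final 0.5 mM), 50 °C
Reagents that add atoms: none
Why: Proposed new method: the chloroenamine turns acid 29 into acid chloride 30 without base or free HCl, slow addition to i-Pr2NEt at high dilution dehydrochlorinates it to vinylketene 31, and the ketene C12=C6 then adds to the internal π bond C7=C11 of the allene in an asynchronous thermal [2+2] in which electrophilic C12 bonds to the central allene carbon C11 and C6 to C7. The closest known reaction type is the intramolecular ketene–allene cycloaddition that gives 2-methylenebicyclo[3.2.0]heptanones and -[4.2.0]octanones from ketenes tethered by three or four atoms; the extension to a nine-atom tether is the new element. The cyclobutanone closes by the cycloaddition itself and the ten-membered carbocycle closes in the same event through the C6–C7 bond, so two rings arise from the open chain, the sp2 centres at C1, C4, C5 and C10 and the two ring-cis olefins leaving few freely rotating bonds in the tether. C7 is set by the face of C7=C11 that C6 reaches, which should be the one anti to the C8–O bond (Felkin–Anh-type control by C8 as positive charge develops at C7), and C6 should end trans to C7 because its α-hydrogen is enolisable under the amine and the trans-fused cyclobutanone should be the less strained one. The step needs ring closure to outrun ketene dimerisation and a [1,5]-hydrogen shift of the vinylketene, which the syringe-pump addition and the moderate temperature should secure, and it needs the substituted rather than the terminal π bond of the allene, which is favoured by its higher nucleophilicity and by the shorter reach of the tether.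

Step 21
Reactants: 32 2-methylenecyclobutanone
Product: 33 15-O-TBDPS α-methylene-γ-butyrolactone
Conditions: 30% aq H2O2, AcOH, 0–5 °C
Reagents that add atoms: hydrogen peroxide, OO
Why: Baeyer–Villiger oxidation: hydrogen peroxide adds to the strained ketone and the secondary allylic carbon C6 should migrate to oxygen in preference to the sp2 carbon C11 and with retention, which inserts O between C12 and C6 and removes the temporary C6–C12 bond; cyclobutanones react under these conditions faster than olefins are epoxidised.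

Step 22
Reactants: 33 silyl ether
Product: 34 target
Conditions: HF·pyridine, pyridine, THF, 0 °C → rt
Reagents that add atoms: none
Why: Fluoride-mediated cleavage of the silyl ether under buffered conditions frees the C15 hydroxyl without acyl migration or conjugate addition to the α-methylene lactone.

**Compound list** (locants C1–C15 as in the plan)

1 | triethyl phosphonoacetate | CCOC(=O)CP(=O)(OCC)OCC | starting material
2 | tert-butyl(2-iodoethoxy)dimethylsilane | CC(C)(C)[Si](C)(C)OCCI | starting material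
3 | ethyl 4-[(tert-butyldimethylsilyl)oxy]-2-(diethoxyphosphoryl)butanoate (racemic) | CCOC(=O)C(CCO[Si](C)(C)C(C)(C)C)P(=O)(OCC)OCC | intermediate
4 | 3-[(4-methoxyphenyl)methoxy]propanal | O=CCCOCc1ccc(OC)cc1 | starting material
5 | ethyl (2E)-2-{2-[(tert-butyldimethylsilyl)oxy]ethyl}-5-[(4-methoxyphenyl)methoxy]pent-2-enoate | O(Cc1ccc(OC)cc1)CC/C=C(/C(=O)OCC)CCO[Si](C)(C)C(C)(C)C | intermediate
6 | (2E)-2-{2-[(tert-butyldimethylsilyl)oxy]ethyl}-5-[(4-methoxyphenyl)methoxy]pent-2-en-1-ol | O(Cc1ccc(OC)cc1)CC/C=C(/CO)CCO[Si](C)(C)C(C)(C)C | intermediate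
7 | tert-butyl{[(2E)-2-{2-[(tert-butyldimethylsilyl)oxy]ethyl}-5-[(4-methoxyphenyl)methoxy]pent-2-en-1-yl]oxy}diphenylsilane | O(Cc1ccc(OC)cc1)CC/C=C(/CO[Si](c2ccccc2)(c2ccccc2)C(C)(C)C)CCO[Si](C)(C)C(C)(C)C | intermediate
8 | (3E)-3-{[(tert-butyldiphenylsilyl)oxy]methyl}-6-[(4-methoxyphenyl)methoxy]hex-3-en-1-ol | O(Cc1ccc(OC)cc1)CC/C=C(/CO[Si](c2ccccc2)(c2ccccc2)C(C)(C)C)CCO | intermediate
9 | tert-butyl{[(2E)-2-(2-iodoethyl)-5-[(4-methoxyphenyl)methoxy]pent-2-en-1-yl]oxy}diphenylsilane | O(Cc1ccc(OC)cc1)CC/C=C(/CO[Si](c2ccccc2)(c2ccccc2)C(C)(C)C)CCI | intermediate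
10 | (4S,5S)-2,2-dimethyl-1,3-dioxolane-4,5-dimethanol (2,3-O-isopropylidene-L-threitol) | OC[C@@H]1OC(C)(C)O[C@H]1CO | starting material
11 | (4R,5R)-2,2-dimethyl-1,3-dioxolane-4,5-dicarbaldehyde | O=C[C@@H]1OC(C)(C)O[C@H]1C=O | intermediate
12 | (4S,5S)-4,5-diethynyl-2,2-dimethyl-1,3-dioxolane | C#C[C@@H]1OC(C)(C)O[C@H]1C#C | intermediate
13 | (4S,5S)-4-ethynyl-2,2-dimethyl-5-{[tri(propan-2-yl)silyl]ethynyl}-1,3-dioxolane | C#C[C@@H]1OC(C)(C)O[C@H]1C#C[Si](C(C)C)(C(C)C)C(C)C | intermediate
14 | (4S,5S)-4-[(5E)-5-{[(tert-butyldiphenylsilyl)oxy]methyl}-8-[(4-methoxyphenyl)methoxy]oct-5-en-1-yn-1-yl]-2,2-dimethyl-5-{[tri(propan-2-yl)silyl]ethynyl}-1,3-dioxolane | O(Cc1ccc(OC)cc1)CC/C=C(/CO[Si](c2ccccc2)(c2ccccc2)C(C)(C)C)CCC#C[C@@H]3OC(C)(C)O[C@H]3C#C[Si](C(C)C)(C(C)C)C(C)C | intermediate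
15 | (E)-alkenylstannane: 14 after syn addition of Bu3Sn (to C10) and H (to C1) across C10≡C1, C2 trans to tin | O(Cc1ccc(OC)cc1)CC/C=C(/CO[Si](c2ccccc2)(c2ccccc2)C(C)(C)C)CC/C=C(/[Sn](CCCC)(CCCC)CCCC)[C@@H]3OC(C)(C)O[C@H]3C#C[Si](C(C)C)(C(C)C)C(C)C | intermediate
16 | (E)-alkenyl iodide acetonide: 15 with iodine in place of Bu3Sn on C10; dioxolane (4R,5S), the descriptor at C9 changing only because of iodine | O(Cc1ccc(OC)cc1)CC/C=C(/CO[Si](c2ccccc2)(c2ccccc2)C(C)(C)C)CC/C=C(/I)[C@@H]3OC(C)(C)O[C@H]3C#C[Si](C(C)C)(C(C)C)C(C)C | intermediate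
17 | alkenyl iodide 8,9-diol (8S,9R): 16 without the acetonide | O(Cc1ccc(OC)cc1)CC/C=C(/CO[Si](c2ccccc2)(c2ccccc2)C(C)(C)C)CC/C=C(/I)[C@H](O)[C@@H](O)C#C[Si](C(C)C)(C(C)C)C(C)C | intermediate
18 | 8-O-triethylsilyl ether of 17 (8S,9R; 9-OH free) | O(Cc1ccc(OC)cc1)CC/C=C(/CO[Si](c2ccccc2)(c2ccccc2)C(C)(C)C)CC/C=C(/I)[C@H](O)[C@@H](O[Si](CC)(CC)CC)C#C[Si](C(C)C)(C(C)C)C(C)C | intermediate
19 | methyl (2E,6E)-6-{[(tert-butyldiphenylsilyl)oxy]methyl}-2-{(1S,2S)-1-hydroxy-2-[(triethylsilyl)oxy]-4-[tri(propan-2-yl)silyl]but-3-yn-1-yl}-9-[(4-methoxyphenyl)methoxy]nona-2,6-dienoate | O(Cc1ccc(OC)cc1)CC/C=C(/CO[Si](c2ccccc2)(c2ccccc2)C(C)(C)C)CC/C=C(/C(=O)OC)[C@H](O)[C@@H](O[Si](CC)(CC)CC)C#C[Si](C(C)C)(C(C)C)C(C)C | intermediate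
20 | silver acetylide of 21 | O(Cc1ccc(OC)cc1)CC/C=C(/CO[Si](c2ccccc2)(c2ccccc2)C(C)(C)C)CC/C=C(/C(=O)OC)[C@H](O)[C@@H](O[Si](CC)(CC)CC)C#C[Ag] | intermediate
21 | methyl (2E,6E)-6-{[(tert-butyldiphenylsilyl)oxy]methyl}-2-{(1S,2S)-1-hydroxy-2-[(triethylsilyl)oxy]but-3-yn-1-yl}-9-[(4-methoxyphenyl)methoxy]nona-2,6-dienoate | O(Cc1ccc(OC)cc1)CC/C=C(/CO[Si](c2ccccc2)(c2ccccc2)C(C)(C)C)CC/C=C(/C(=O)OC)[C@H](O)[C@@H](O[Si](CC)(CC)CC)C#C | intermediate
22 | Mannich base: 21 carrying CH2N(c-C6H11)2 on the alkyne terminus | O(Cc1ccc(OC)cc1)CC/C=C(/CO[Si](c2ccccc2)(c2ccccc2)C(C)(C)C)CC/C=C(/C(=O)OC)[C@H](O)[C@@H](O[Si](CC)(CC)CC)C#CCN(C3CCCCC3)C3CCCCC3 | intermediate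
23 | methyl (2E,6E)-6-{[(tert-butyldiphenylsilyl)oxy]methyl}-2-{(1S,2S)-1-hydroxy-2-[(triethylsilyl)oxy]penta-3,4-dien-1-yl}-9-[(4-methoxyphenyl)methoxy]nona-2,6-dienoate | O(Cc1ccc(OC)cc1)CC/C=C(/CO[Si](c2ccccc2)(c2ccccc2)C(C)(C)C)CC/C=C(/C(=O)OC)[C@H](O)[C@@H](O[Si](CC)(CC)CC)C=C=C | intermediate
24 | methyl (2E,6E)-2-{(1S,2S)-1-(acetyloxy)-2-[(triethylsilyl)oxy]penta-3,4-dien-1-yl}-6-{[(tert-butyldiphenylsilyl)oxy]methyl}-9-[(4-methoxyphenyl)methoxy]nona-2,6-dienoate | O(Cc1ccc(OC)cc1)CC/C=C(/CO[Si](c2ccccc2)(c2ccccc2)C(C)(C)C)CC/C=C(/C(=O)OC)[C@H](OC(C)=O)[C@@H](O[Si](CC)(CC)CC)C=C=C | intermediate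
25 | methyl (2E,6E)-2-[(1S,2S)-1-(acetyloxy)-2-hydroxypenta-3,4-dien-1-yl]-6-{[(tert-butyldiphenylsilyl)oxy]methyl}-9-[(4-methoxyphenyl)methoxy]nona-2,6-dienoate | O(Cc1ccc(OC)cc1)CC/C=C(/CO[Si](c2ccccc2)(c2ccccc2)C(C)(C)C)CC/C=C(/C(=O)OC)[C@H](OC(C)=O)[C@@H](O)C=C=C | intermediate
26 | methyl (2E,6E)-2-{(1S,2S)-1-(acetyloxy)-2-[(2-methylpropanoyl)oxy]penta-3,4-dien-1-yl}-6-{[(tert-butyldiphenylsilyl)oxy]methyl}-9-[(4-methoxyphenyl)methoxy]nona-2,6-dienoate | O(Cc1ccc(OC)cc1)CC/C=C(/CO[Si](c2ccccc2)(c2ccccc2)C(C)(C)C)CC/C=C(/C(=O)OC)[C@H](OC(C)=O)[C@@H](OC(=O)C(C)C)C=C=C | intermediate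
27 | methyl (2E,6E)-2-{(1S,2S)-1-(acetyloxy)-2-[(2-methylpropanoyl)oxy]penta-3,4-dien-1-yl}-6-{[(tert-butyldiphenylsilyl)oxy]methyl}-9-hydroxynona-2,6-dienoate | OCC/C=C(/CO[Si](c1ccccc1)(c1ccccc1)C(C)(C)C)CC/C=C(/C(=O)OC)[C@H](OC(C)=O)[C@@H](OC(=O)C(C)C)C=C=C | intermediate
28 | methyl (2E,6E)-2-{(1S,2S)-1-(acetyloxy)-2-[(2-methylpropanoyl)oxy]penta-3,4-dien-1-yl}-6-{[(tert-butyldiphenylsilyl)oxy]methyl}-9-oxonona-2,6-dienoate | O=CC/C=C(/CO[Si](c1ccccc1)(c1ccccc1)C(C)(C)C)CC/C=C(/C(=O)OC)[C@H](OC(C)=O)[C@@H](OC(=O)C(C)C)C=C=C | intermediate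
29 | (3E,7E,9S,10S)-9-(acetyloxy)-4-{[(tert-butyldiphenylsilyl)oxy]methyl}-8-(methoxycarbonyl)-10-[(2-methylpropanoyl)oxy]trideca-3,7,11,12-tetraenoic acid | OC(=O)C/C=C(/CO[Si](c1ccccc1)(c1ccccc1)C(C)(C)C)CC/C=C(/C(=O)OC)[C@H](OC(C)=O)[C@@H](OC(=O)C(C)C)C=C=C | intermediate
30 | acid chloride of 29 | ClC(=O)C/C=C(/CO[Si](c1ccccc1)(c1ccccc1)C(C)(C)C)CC/C=C(/C(=O)OC)[C@H](OC(C)=O)[C@@H](OC(=O)C(C)C)C=C=C | intermediate
31 | vinylketene from 30 by loss of HCl (O=C12=C6H–C5H=C4; rest as 29) | O=C=C/C=C(/CO[Si](c1ccccc1)(c1ccccc1)C(C)(C)C)CC/C=C(/C(=O)OC)[C@H](OC(C)=O)[C@@H](OC(=O)C(C)C)C=C=C | intermediate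
32 | trans-fused 2-methylenecyclobutanone (6R,7R,8S,9S; 1(10)E,4E): germacradiene ring closed, C12 bonded to C6 and C11, 8-O-isobutyryl, 9-O-acetyl, 14-methyl ester, 15-O-TBDPS | C=C1C(=O)[C@@H]2/C=C(/CO[Si](c3ccccc3)(c3ccccc3)C(C)(C)C)CC/C=C(/C(=O)OC)[C@H](OC(C)=O)[C@@H](OC(=O)C(C)C)[C@@H]12 | intermediate
33 | 15-O-(tert-butyldiphenylsilyl) ether of the target (6R,7S,8S,9S) | C=C1C(=O)O[C@@H]2/C=C(/CO[Si](c3ccccc3)(c3ccccc3)C(C)(C)C)CC/C=C(/C(=O)OC)[C@H](OC(C)=O)[C@@H](OC(=O)C(C)C)[C@@H]12 | intermediate
34 | methyl (3aS,4S,5S,6E,10E,11aR)-5-(acetyloxy)-10-(hydroxymethyl)-3-methylidene-4-[(2-methylpropanoyl)oxy]-2-oxo-2,3,3a,4,5,8,9,11a-octahydrocyclodeca[b]furan-6-carboxylate | C=C1C(=O)O[C@@H]2/C=C(/CO)CC/C=C(/C(=O)OC)[C@H](OC(C)=O)[C@@H](OC(=O)C(C)C)[C@@H]12 | target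

**Step count and risks**

Total: 22 steps. Longest linear sequence: 20 steps (1–6, then 9–22).

Most likely to fail:

1. Step 20 (Proposed new method). The ketene may be consumed by dimerisation, oligomerisation or a [1,5]-hydrogen shift (C3–H to C12) before the ten-membered ring closes, or the cycloaddition may take the terminal π bond of the allene or the wrong face at C7. The fallback replaces the ketene by a keteniminium ion, whose [2+2] cycloaddition to olefins is an established intramolecular route to cyclobutanones and which does not dimerise; the ten-membered ring size is untested for it as well. It sets out from acid 29: coupling with pyrrolidine (EDC·HCl, DMAP, CH2Cl2) gives the pyrrolidine amide F1; Tf2O and 2,4,6-collidine in ClCH2CH2Cl at high dilution give the keteniminium triflate F2, which should close to the cyclobutaniminium triflate F3; hydrolysis with aqueous NaHCO3 comes back to the route at cyclobutanone 32.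

2. Step 21. Hydrogen peroxide may add conjugatively to the exocyclic enone, the C4=C5 olefin may be epoxidised, or the vinylic carbon C11 may migrate instead of C6. The fallback masks the enone first. Setting out from 32, Me2NH in THF at 0 °C adds to C13 to give the β-amino ketone F4 (C11 epimers); H2O2 in AcOH, in which the amine is protonated and so protected, should give the amino lactone F5 by migration of C6; MeI gives the trimethylammonium iodide F6, and NaHCO3 eliminates trimethylamine to come back to the route at lactone 33.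

3. Step 17. While O8 is free, γ-lactonisation onto the C14 ester or acetyl migration from O9 may compete with acylation. The fallback exchanges silyl for acyl without freeing the hydroxyl: setting out from 24, isobutyric anhydride and catalytic Bi(OTf)3 in MeCN at 0 °C should convert the triethylsilyl ether directly into the isobutyrate and come back to the route at 26; this fallback makes no new compound (F0).

**Further compounds**

F1 | step 20 | pyrrolidine amide of acid 29 | O=C(C/C=C(/CO[Si](c1ccccc1)(c1ccccc1)C(C)(C)C)CC/C=C(/C(=O)OC)[C@H](OC(C)=O)[C@@H](OC(=O)C(C)C)C=C=C)N1CCCC1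
F2 | step 20 | keteniminium triflate derived from F1 | C1CC[N+](C1)=C=C/C=C(/CO[Si](c2ccccc2)(c2ccccc2)C(C)(C)C)CC/C=C(/C(=O)OC)[C@H](OC(C)=O)[C@@H](OC(=O)C(C)C)C=C=C.[O-]S(=O)(=O)C(F)(F)F
F3 | step 20 | cyclobutaniminium triflate (pyrrolidinium analogue of 32) | C=C1C(=[N+]3CCCC3)[C@@H]2/C=C(/CO[Si](c4ccccc4)(c4ccccc4)C(C)(C)C)CC/C=C(/C(=O)OC)[C@H](OC(C)=O)[C@@H](OC(=O)C(C)C)[C@@H]12.[O-]S(=O)(=O)C(F)(F)F
F4 | step 21 | dimethylamine adduct of 32 (β-amino ketone, C11 epimers) | CN(C)CC1C(=O)[C@@H]2/C=C(/CO[Si](c3ccccc3)(c3ccccc3)C(C)(C)C)CC/C=C(/C(=O)OC)[C@H](OC(C)=O)[C@@H](OC(=O)C(C)C)[C@@H]12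
F5 | step 21 | amino lactone (dimethylamine adduct of 33) | CN(C)CC1C(=O)O[C@@H]2/C=C(/CO[Si](c3ccccc3)(c3ccccc3)C(C)(C)C)CC/C=C(/C(=O)OC)[C@H](OC(C)=O)[C@@H](OC(=O)C(C)C)[C@@H]12
F6 | step 21 | trimethylammonium iodide of F5 | C[N+](C)(C)CC1C(=O)O[C@@H]2/C=C(/CO[Si](c3ccccc3)(c3ccccc3)C(C)(C)C)CC/C=C(/C(=O)OC)[C@H](OC(C)=O)[C@@H](OC(=O)C(C)C)[C@@H]12.[I-]
F0 | step 17 | none | none
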